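The route rests on cutting the aryl ether bond O11–C10a of the dihydrofuran ring C, so ring D never needs a 2'-oxygen. The feature used is that C10a of ring D lies ortho to C6b and meta to the C9 methoxy group. This is the carbon that the polarised 3-methoxyaryne C10≡C10a offers to a nucleophile. In one operation a lithium amide turns a 3'-bromo-4'-methoxyphenyl group into this aryne, and the cis C11a alkoxide closes ring C without touching either stereocentre. The precursor 11 is a (3S,4S)-cis-isoflavan-4-ol carrying the O5/C6-fused dimethylchroman ring and a 7-OTIPS group. It is made by Ru transfer hydrogenation with dynamic kinetic resolution.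

Key step: step 7

Remark: the target SMILES is read as the cis-fused (6aS,11aS) enantiomer. Isoflavone numbering (C2, C3, C4, C5–C8, primed aryl ring) is used for 3–11 and pterocarpan numbering for 12–15. Isoflavone C3/C4/C2'/C3'/C7/C8 correspond to pterocarpan C6a/C11a/C10a/C10/C3/C4.

Step 1
Reactants: 1 phloroglucinol; 2 2-(3-bromo-4-methoxyphenyl)acetic acid
Product: 4 3-(3-bromo-4-methoxyphenyl)-5,7-dihydroxy-4H-chromen-4-one, via deoxybenzoin 3 (not isolated)
Conditions: BF3·OEt2 (as solvent), 85 °C; then DMF, MsCl, 60 °C; H2O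
Reagents that add atoms: N,N-dimethylformamide, CN(C)C=O
Why: BF3-promoted Friedel–Crafts C-acylation of the symmetric triphenol can give only one deoxybenzoin, and Vilsmeier-type formylation of its activated CH2 by the DMF–MsCl iminium salt followed by loss of dimethylamine closes the pyranone, either ortho hydroxyl giving the same isoflavone.

Step 2
Reactants: 4 3-(3-bromo-4-methoxyphenyl)-5,7-dihydroxy-4H-chromen-4-one
Product: 5 3-(3-bromo-4-methoxyphenyl)-5-hydroxy-7-(triisopropylsilyloxy)-4H-chromen-4-one
Conditions: TIPSCl (1.1 equiv), imidazole, DMF, 0 °C to rt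
Reagents that add atoms: triisopropylsilyl chloride, CC(C)[Si](Cl)(C(C)C)C(C)C
Why: Selective silylation should occur at the acidic, unhindered 7-OH because the 5-OH is locked in a hydrogen bond to C4=O, and TIPS is chosen because it later shields C8–H from metalation and leaves with fluoride instead of acid or hydrogen.

Step 3
Reactants: 5 3-(3-bromo-4-methoxyphenyl)-5-hydroxy-7-(triisopropylsilyloxy)-4H-chromen-4-one; 6 3-chloro-3-methylbut-1-yne (3 equiv)
Product: 7 3-(3-bromo-4-methoxyphenyl)-5-(2-methylbut-3-yn-2-yloxy)-7-(triisopropylsilyloxy)-4H-chromen-4-one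
Conditions: CuCl2 (5 mol %), DBU, dry MeCN, 0 °C to rt
Reagents that add atoms: none
Why: Copper-catalysed propargylic etherification runs through a strongly electrophilic copper acetylide/allenylidene cation that even the weakly nucleophilic 5-phenoxide freed by DBU should trap at the tertiary carbon, and the cold, carbonate-free and water-free medium should spare the activated aryl silyl ether, the C–Br bond and the pyranone.

Step 4
Reactants: 7 3-(3-bromo-4-methoxyphenyl)-5-(2-methylbut-3-yn-2-yloxy)-7-(triisopropylsilyloxy)-4H-chromen-4-one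
Product: 8 9-(3-bromo-4-methoxyphenyl)-2,2-dimethyl-5-(triisopropylsilyloxy)-2H,10H-pyrano[2,3-f]chromen-10-one
Conditions: o-xylene, 140 °C
Reagents that add atoms: none
Why: The aromatic propargyl Claisen rearrangement can reach only C6, since the other ortho position C4a is quaternary, and the following 1,5-hydrogen shift and oxa-6π electrocyclisation give the 2,2-dimethylchromene fused through O5 and C6.

Step 5
Reactants: 8 9-(3-bromo-4-methoxyphenyl)-2,2-dimethyl-5-(triisopropylsilyloxy)-2H,10H-pyrano[2,3-f]chromen-10-one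
Product: 9 9-(3-bromo-4-methoxyphenyl)-2,2-dimethyl-5-(triisopropylsilyloxy)-3,4-dihydro-2H,10H-pyrano[2,3-f]chromen-10-one
Conditions: H2 (4 bar), RhCl(PPh3)3 (5 mol %), PhMe–EtOH, 40 °C
Reagents that add atoms: none
Why: Homogeneous hydrogenation with Wilkinson's catalyst should saturate the cis-disubstituted chromene alkene while leaving the C–Br bond and the trisubstituted C2=C3 vinylogous ester alone, which avoids the hydrodebromination expected over heterogeneous palladium.

Step 6
Reactants: 9 9-(3-bromo-4-methoxyphenyl)-2,2-dimethyl-5-(triisopropylsilyloxy)-3,4-dihydro-2H,10H-pyrano[2,3-f]chromen-10-one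
Product: 11 (3S,4S)-cis-3-(3-bromo-4-methoxyphenyl)chroman-4-ol bearing the O5/C6-fused 2,2-dimethyldihydropyran ring and 7-OTIPS, via racemising isoflavanone 10 (not isolated)
Conditions: RuCl[(S,S)-TsDPEN](p-cymene) (5 mol %), HCO2H–Et3N (1:1), EtOAc, 40 °C; NaHCO3 work-up, Et3N-washed silica
Reagents that add atoms: none
Why: In this Noyori–Ikariya asymmetric transfer hydrogenation cascade Ru–H first reduces C2=C3 in the 1,4-sense to 10, whose C3–H epimerises quickly through the enol in the amine medium, and the (S,S)-catalyst then reduces the (3S)-ketone much faster by hydride delivery to the Re face of C4 anti to the aryl group, so dynamic kinetic resolution sets C4 as S (catalyst control) and C3 as S (cis to the hydroxyl).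

Step 7
Reactants: 11 (3S,4S)-cis-3-(3-bromo-4-methoxyphenyl)chroman-4-ol bearing the O5/C6-fused 2,2-dimethyldihydropyran ring and 7-OTIPS
Product: 14 (6aS,11aS)-3-O-TIPS pterocarpan (silyl ether of the target), via lithium alkoxide aryne 12 (not isolated), via C10 aryllithium 13 (not isolated)
Conditions: LiTMP (4 equiv, from TMPH + n-BuLi), THF (0.02 M), −78 °C to 0 °C; aq NH4Cl
Reagents that add atoms: none
Why: LiTMP first forms the C4 lithium alkoxide and then removes C2'–H, the only hydrogen ortho to bromine because the other neighbour carries the methoxy group, and the 2-bromoaryllithium loses LiBr at once to give the single aryne 12 (C10≡C10a). The alkoxide oxygen adds in the aryne plane to C10a in a 5-exo-dig closure (ring O11–C11a–C6a–C6b–C10a), and the C10 aryllithium 13, stabilised by the adjacent methoxy group, is protonated by TMPH or on quench. The closest known reaction type is the base-induced aryne cyclisation of 2-(3-halophenyl)ethanols to 2,3-dihydrobenzofurans, combined with amide-base generation of 3-methoxyarynes from 4-substituted 2-bromoanisoles. No stereocentre is created, because the C11a–O and C6a–C6b bonds stay intact and the cis relation from step 6 holds oxygen and aryl ring gauche on one face, so the cis B/C fusion is inherited. The step needs regioselectivity, which the two-carbon tether and the inductive bias of the 3-methoxyaryne both direct to C10a, and it needs ring closure to outrun amine addition, which the hindered TMPH and high dilution favour. The bulky TIPS group keeps C8–H from being lithiated and prevents a free C3 phenoxide from expelling O11.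

Step 8
Reactants: 14 (6aS,11aS)-3-O-TIPS pterocarpan
Product: 15 target, (6aS,11aS)-3-hydroxy-9-methoxypterocarpan with a 2,2-dimethyl-3,4-dihydro-2H-pyran ring fused through O at C1 and CH2 at C2
Conditions: TBAF (1.2 equiv), AcOH (1.2 equiv), THF, 0 °C
Reagents that add atoms: none
Why: Fluoride-induced Si–O cleavage buffered with acetic acid keeps the liberated C3 phenol protonated, so it cannot open ring C through a para-quinone methide, and no acid strong enough to ionise C11a–O11 or the tertiary pyran ether is present, so both stereocentres and the ring-fusion pattern should persist.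

Compound list
1 | phloroglucinol | Oc1cc(O)cc(O)c1 | starting material
2 | 2-(3-bromo-4-methoxyphenyl)acetic acid | COc1ccc(CC(=O)O)cc1Br | starting material
3 | 2-(3-bromo-4-methoxyphenyl)-1-(2,4,6-trihydroxyphenyl)ethan-1-one (deoxybenzoin, not isolated) | COc1ccc(CC(=O)c2c(O)cc(O)cc2O)cc1Br | intermediate
4 | 3-(3-bromo-4-methoxyphenyl)-5,7-dihydroxy-4H-chromen-4-one | O=C1C(c2ccc(OC)c(Br)c2)=COc2cc(O)cc(O)c12 | intermediate
5 | 3-(3-bromo-4-methoxyphenyl)-5-hydroxy-7-(triisopropylsilyloxy)-4H-chromen-4-one | O=C1C(c2ccc(OC)c(Br)c2)=COc2cc(O[Si](C(C)C)(C(C)C)C(C)C)cc(O)c12 | intermediate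
6 | 3-chloro-3-methylbut-1-yne | CC(C)(Cl)C#C | starting material
7 | 3-(3-bromo-4-methoxyphenyl)-5-(2-methylbut-3-yn-2-yloxy)-7-(triisopropylsilyloxy)-4H-chromen-4-one | O=C1C(c2ccc(OC)c(Br)c2)=COc2cc(O[Si](C(C)C)(C(C)C)C(C)C)cc(OC(C)(C)C#C)c12 | intermediate
8 | 9-(3-bromo-4-methoxyphenyl)-2,2-dimethyl-5-(triisopropylsilyloxy)-2H,10H-pyrano[2,3-f]chromen-10-one (chromene fused at isoflavone O5/C6) | O=C1C(c2ccc(OC)c(Br)c2)=COc2cc(O[Si](C(C)C)(C(C)C)C(C)C)c3C=CC(C)(C)Oc3c12 | intermediate
9 | 9-(3-bromo-4-methoxyphenyl)-2,2-dimethyl-5-(triisopropylsilyloxy)-3,4-dihydro-2H,10H-pyrano[2,3-f]chromen-10-one | O=C1C(c2ccc(OC)c(Br)c2)=COc2cc(O[Si](C(C)C)(C(C)C)C(C)C)c3CCC(C)(C)Oc3c12 | intermediate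
10 | racemising isoflavanone, the 2,3-dihydro derivative of 9 (C3 configurationally labile, not isolated) | O=C1C(c2ccc(OC)c(Br)c2)COc2cc(O[Si](C(C)C)(C(C)C)C(C)C)c3CCC(C)(C)Oc3c12 | intermediate
11 | (9S,10S)-9-(3-bromo-4-methoxyphenyl)-2,2-dimethyl-5-(triisopropylsilyloxy)-3,4,9,10-tetrahydro-2H,8H-pyrano[2,3-f]chromen-10-ol, i.e. the (3S,4S)-cis-isoflavan-4-ol | O[C@@H]1c2c(cc(O[Si](C(C)C)(C(C)C)C(C)C)c3c2OC(C)(C)CC3)OC[C@@H]1c1ccc(OC)c(Br)c1 | intermediate
12 | lithium alkoxide of 11 with the aryl ring as the C2'≡C3' (C10a≡C10) aryne (not isolated) | [Li]O[C@@H]1c2c(cc(O[Si](C(C)C)(C(C)C)C(C)C)c3c2OC(C)(C)CC3)OC[C@@H]1C1=CC=C(OC)C#C1 | intermediate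
13 | (6aS,11aS)-10-lithio-3-O-TIPS pterocarpan (not isolated) | COc1ccc2c(c1[Li])O[C@@H]1c3c(cc(O[Si](C(C)C)(C(C)C)C(C)C)c4c3OC(C)(C)CC4)OC[C@H]21 | intermediate
14 | (6aS,11aS)-3-O-TIPS pterocarpan (silyl ether of the target) | COc1ccc2c(c1)O[C@@H]1c3c(cc(O[Si](C(C)C)(C(C)C)C(C)C)c4c3OC(C)(C)CC4)OC[C@H]21 | intermediate
15 | CNP0207547.1, (6aS,11aS)-3-hydroxy-9-methoxypterocarpan with the 2,2-dimethyldihydropyran ring at O1/C2 | COc1ccc2c(c1)O[C@@H]1c3c(cc(O)c4c3OC(C)(C)CC4)OC[C@H]21 | target

Total step count: 8. Longest linear sequence: 8 (1 to 15; 2 and 6 are purchased).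

Steps most likely to fail

Step 7. Removal of the hindered C2'–H, flanked by bromine and the chromanyl group, may be slow. Bromine migration, amine addition to the aryne or base-induced breakdown of the benzylic alkoxide could then compete with ring closure. The fallback forms the same O11–C10a bond by metal-catalysed intramolecular C–O coupling of the ortho-bromo isomer. It sets out from 1. Commercial 2-(2-bromo-4-methoxyphenyl)acetic acid is carried through the chemistry of steps 1–6. This gives in turn the deoxybenzoin F1 (not isolated), the 2'-bromo isoflavone F2, its 7-O-TIPS ether F3, the 5-O-dimethylpropargyl ether F4, the chromene F5, the chroman F6, the isoflavanone F7 (not isolated) and the (3S,4S)-cis alcohol F8. A Buchwald–Hartwig-type etherification (Pd(OAc)2, a bulky di-tert-butylbiarylphosphine, Cs2CO3, toluene, 70 °C) or an Ullmann variant (CuI, 1,10-phenanthroline) then closes ring C with retention at both centres. The route is rejoined at 14.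

Step 3. O-Alkylation of the hydrogen-bonded 5-OH may be sluggish, so that elimination of the tertiary chloride and silyl transfer away from O7 take over. The fallback makes the C6–C bond first and the O5–C bond last, and it sets out from 5.
- Hydroxyl-directed iodination with benzyltrimethylammonium dichloroiodate and CaCO3 in CH2Cl2–MeOH should give the 6-iodo isoflavone F9.
- Stille coupling with tributyl(3-methylbut-2-enyl)stannane (PdCl2(PPh3)2, DMF, 80 °C), where the C–I bond reacts ahead of C–Br, should give the 6-prenyl isoflavone F10.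
- Acid-catalysed Markovnikov hydroalkoxylation (catalytic p-TsOH, toluene, 60 °C) can use only O5, because O7 is silylated.

This sequence replaces steps 3–5 and comes back to the route at 9.

Step 6. The 1,4-reduction of the electron-rich vinylogous ester may stall. A long reaction time would then expose the ionisable benzylic alcohol and the silyl ether to the medium and erode selectivity. The fallback separates the two reductions and sets out from 9. DIBAL-H (THF–toluene, −78 °C) performs the conjugate reduction through the aluminium enolate, and 10 is now isolated as the racemate. Compound 10 alone is then submitted to the transfer-hydrogenative dynamic kinetic resolution with the same (S,S)-Ru catalyst in amine-rich formate for a short time. The route is rejoined at 11.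

Further compounds
F1 | step 7 | 2-(2-bromo-4-methoxyphenyl)-1-(2,4,6-trihydroxyphenyl)ethan-1-one | COc1ccc(CC(=O)c2c(O)cc(O)cc2O)c(Br)c1
F2 | step 7 | 3-(2-bromo-4-methoxyphenyl)-5,7-dihydroxy-4H-chromen-4-one | O=C1C(c2ccc(OC)cc2Br)=COc2cc(O)cc(O)c12
F3 | step 7 | 3-(2-bromo-4-methoxyphenyl)-5-hydroxy-7-(triisopropylsilyloxy)-4H-chromen-4-one | O=C1C(c2ccc(OC)cc2Br)=COc2cc(O[Si](C(C)C)(C(C)C)C(C)C)cc(O)c12
F4 | step 7 | 3-(2-bromo-4-methoxyphenyl)-5-(2-methylbut-3-yn-2-yloxy)-7-(triisopropylsilyloxy)-4H-chromen-4-one | O=C1C(c2ccc(OC)cc2Br)=COc2cc(O[Si](C(C)C)(C(C)C)C(C)C)cc(OC(C)(C)C#C)c12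
F5 | step 7 | 9-(2-bromo-4-methoxyphenyl)-2,2-dimethyl-5-(triisopropylsilyloxy)-2H,10H-pyrano[2,3-f]chromen-10-one | O=C1C(c2ccc(OC)cc2Br)=COc2cc(O[Si](C(C)C)(C(C)C)C(C)C)c3C=CC(C)(C)Oc3c12
F6 | step 7 | 9-(2-bromo-4-methoxyphenyl)-2,2-dimethyl-5-(triisopropylsilyloxy)-3,4-dihydro-2H,10H-pyrano[2,3-f]chromen-10-one | O=C1C(c2ccc(OC)cc2Br)=COc2cc(O[Si](C(C)C)(C(C)C)C(C)C)c3CCC(C)(C)Oc3c12
F7 | step 7 | racemising isoflavanone, the 2,3-dihydro derivative of F6 | O=C1C(c2ccc(OC)cc2Br)COc2cc(O[Si](C(C)C)(C(C)C)C(C)C)c3CCC(C)(C)Oc3c12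
F8 | step 7 | (3S,4S)-cis-3-(2-bromo-4-methoxyphenyl)chroman-4-ol with the O5/C6-fused dimethyldihydropyran ring and 7-OTIPS | O[C@@H]1c2c(cc(O[Si](C(C)C)(C(C)C)C(C)C)c3c2OC(C)(C)CC3)OC[C@@H]1c1ccc(OC)cc1Br
F9 | step 3 | 3-(3-bromo-4-methoxyphenyl)-5-hydroxy-6-iodo-7-(triisopropylsilyloxy)-4H-chromen-4-one | O=C1C(c2ccc(OC)c(Br)c2)=COc2cc(O[Si](C(C)C)(C(C)C)C(C)C)c(I)c(O)c12
F10 | step 3 | 3-(3-bromo-4-methoxyphenyl)-5-hydroxy-6-(3-methylbut-2-enyl)-7-(triisopropylsilyloxy)-4H-chromen-4-one | O=C1C(c2ccc(OC)c(Br)c2)=COc2cc(O[Si](C(C)C)(C(C)C)C(C)C)c(CC=C(C)C)c(O)c12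
F0 | step 6 | none | none
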